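**Retrosynthetic overview**
- Target 13 ⇒ aryl iodide 12 + isoprene: the C3a–C3 and O1–C2 bonds come from an enantioselective palladium-catalysed Heck/Tsuji–Trost heteroannulation, which closes the dihydrofuran ring and sets C2.
- 12 ⇒ iodo Mannich base 5 + pyrone 10 (benzylic C–C bond by o-quinone methide Michael addition); 10 ⇒ acyclic triketo ester 8 (lactone C–O bond, pyrone ring).
- 5 ⇒ phloroglucinol by acylation, mono-iodination (iodine is first a blocking group, later the Heck handle) and aminomethylation; 8 ⇒ dianion of methyl 3-oxopentanoate + a propionyl Weinreb amide.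
- Ring order: the benzene ring is bought; the pyrone ring and then the dihydrofuran ring are both closed in the same final one-pot operation.

The enantiomer of the TY-Phos-type sulfinamide monophosphine ligand used is the one that gives the 2R product; a model run shows which that is.

Step 1
Reactants: 1 phloroglucinol; 2 isobutyryl chloride
Product: 3 2-methyl-1-(2,4,6-trihydroxyphenyl)propan-1-one
Conditions: AlCl3 (3 equiv), PhNO2, 25 → 80 °C; ice/aq. HCl
Reagents that add atoms: none
Why: Friedel–Crafts acylation of the very electron-rich triphenol gives the C-acyl product, and the aluminium-chelated aryl ketone formed is deactivated towards a second acylation.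

Step 2
Reactants: 3 2-methyl-1-(2,4,6-trihydroxyphenyl)propan-1-one
Product: 4 1-(2,4,6-trihydroxy-3-iodophenyl)-2-methylpropan-1-one
Conditions: I2 (1.0 equiv, slow addition), NaHCO3, THF/H2O 1:1, 0 °C, dark
Reagents that add atoms: iodine, II
Why: Electrophilic aromatic iodination of the phenoxide at one of the two equivalent free ring carbons; the first iodine lowers the nucleophilicity of the ring so that one equivalent stops mainly at the monoiodide, which now carries both a blocking group and the later Heck handle.

Step 3
Reactants: 4 1-(2,4,6-trihydroxy-3-iodophenyl)-2-methylpropan-1-one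
Product: 5 1-{3-[(dimethylamino)methyl]-2,4,6-trihydroxy-5-iodophenyl}-2-methylpropan-1-one
Conditions: CH2(NMe2)2 (1.1 equiv), MeCN, 0 °C → rt; used directly
Reagents that add atoms: bis(dimethylamino)methane, CN(C)CN(C)C
Why: Phenolic Mannich reaction: the acidic phenol protonates the aminal to the iminium ion, which can only attack the single remaining ring carbon, and the neutral medium avoids protodeiodination.

Step 4
Reactants: 6 methyl 3-oxopentanoate; 7 N-methoxy-N-methylpropanamide
Product: 8 methyl 4-methyl-3,5-dioxoheptanoate
Conditions: LiN(iPr)2 (2.2 equiv), THF, −78 → 0 °C; then 7, −78 → 0 °C; 1 M HCl to pH 4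
Reagents that add atoms: none
Why: Harris-type γ-acylation of a β-keto ester dianion: the more basic γ-carbanion attacks the Weinreb amide, whose chelated tetrahedral adduct prevents over-addition, and the enolisable C4 centre of 8 is of no consequence because it becomes sp2 in the pyrone.

Step 5
Reactants: 5 1-{3-[(dimethylamino)methyl]-2,4,6-trihydroxy-5-iodophenyl}-2-methylpropan-1-one; 8 methyl 4-methyl-3,5-dioxoheptanoate; 9 isoprene
Product: 13 6-ethyl-4-hydroxy-3-{[(2R)-4,6-dihydroxy-5-(2-methylpropanoyl)-2-(prop-1-en-2-yl)-2,3-dihydro-1-benzofuran-7-yl]methyl}-5-methyl-2H-pyran-2-one, via pyrone 10 (not isolated), via quinone methide 11 (not isolated), via aryl iodide 12 (not isolated)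
Conditions: 8 (1.1 equiv), DBU (2.5 equiv), 1,4-dioxane, 90 °C, 1 h; add 5, 90 °C, 2 h, N2 sweep; cool, add 9 (5 equiv), Pd2(dba)3·CHCl3 (5 mol %), TY-Phos-type sulfinamide monophosphine (20 mol %; the unlike diastereomer, of the enantiomeric series that gives the 2R product), K2CO3 (2 equiv), 60 °C, sealed tube; aq. citric acid (pH 4)
Reagents that add atoms: none
Why: Proposed new method: a one-pot merger of three known reaction types, namely DBU lactonisation of a 3,5-dioxo ester to the 4-hydroxy-2-pyrone (pyrone ring), Michael addition of the pyronate C3 to the o-quinone methide released thermally from the phenolic Mannich base (no homodimer is possible because neither partner has a second free site), and an enantioselective Larock-type Heck/Tsuji–Trost heteroannulation of an o-halophenol with a 1,3-diene, in which the aryl–palladium species adds to the unsubstituted vinyl terminus of isoprene and the resulting π-allyl complex is closed by the most acidic, para-to-acyl phenoxide on the ligand-selected face to set C2 as R (dihydrofuran ring).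

**Compound list**
1 | phloroglucinol (benzene-1,3,5-triol) | Oc1cc(O)cc(O)c1 | starting material
2 | isobutyryl chloride (2-methylpropanoyl chloride) | CC(C)C(Cl)=O | starting material
3 | 2-methyl-1-(2,4,6-trihydroxyphenyl)propan-1-one | CC(C)C(=O)c1c(O)cc(O)cc1O | intermediate
4 | 1-(2,4,6-trihydroxy-3-iodophenyl)-2-methylpropan-1-one | CC(C)C(=O)c1c(O)cc(O)c(I)c1O | intermediate
5 | 1-{3-[(dimethylamino)methyl]-2,4,6-trihydroxy-5-iodophenyl}-2-methylpropan-1-one | CC(C)C(=O)c1c(O)c(CN(C)C)c(O)c(I)c1O | intermediate
6 | methyl 3-oxopentanoate | CCC(=O)CC(=O)OC | starting material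
7 | N-methoxy-N-methylpropanamide | CCC(=O)N(C)OC | starting material
8 | methyl 4-methyl-3,5-dioxoheptanoate (racemic, enolisable C4) | CCC(=O)C(C)C(=O)CC(=O)OC | intermediate
9 | isoprene (2-methylbuta-1,3-diene) | C=CC(C)=C | starting material
10 | 6-ethyl-4-hydroxy-5-methyl-2H-pyran-2-one | CCc1oc(=O)cc(O)c1C | intermediate
11 | 3,5-dihydroxy-2-iodo-6-methylidene-4-(2-methylpropanoyl)cyclohexa-2,4-dien-1-one | C=C1C(=O)C(I)=C(O)C(C(=O)C(C)C)=C1O | intermediate
12 | 6-ethyl-4-hydroxy-5-methyl-3-{[2,4,6-trihydroxy-3-iodo-5-(2-methylpropanoyl)phenyl]methyl}-2H-pyran-2-one | CCc1oc(=O)c(Cc2c(O)c(I)c(O)c(C(=O)C(C)C)c2O)c(O)c1C | intermediate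
13 | 6-ethyl-4-hydroxy-3-{[(2R)-4,6-dihydroxy-5-(2-methylpropanoyl)-2-(prop-1-en-2-yl)-2,3-dihydro-1-benzofuran-7-yl]methyl}-5-methyl-2H-pyran-2-one | C=C(C)[C@H]1Cc2c(O)c(C(=O)C(C)C)c(O)c(Cc3c(O)c(C)c(CC)oc3=O)c2O1 | target

**Step count**
Total: 5 steps. Longest linear sequence: 4 steps (1 → 3 → 4 → 5 → 13); step 4 is the convergent branch.

**Three steps most likely to fail, with fallbacks**

First, step 5. The palladium stage must work on a polyanionic, fully substituted tri-oxygenated aryl iodide. It can fail through protodeiodination, closure by an ortho-to-acyl phenoxide, insertion at the wrong alkene of isoprene, or loss of ee by re-ionisation of the allylic aryl ether.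

The fallback sets out from 4 and moves the annulation to the simple iodophenol, which is closest to known tremetone-type substrates. The same palladium/ligand system (Pd2(dba)3·CHCl3, K2CO3, isoprene, dioxane, 60 °C; ligand enantiomer matched to the required C2 configuration) on 4 gives (2R)-1-[4,6-dihydroxy-2-(prop-1-en-2-yl)-2,3-dihydro-1-benzofuran-5-yl]-2-methylpropan-1-one F1. Bis(dimethylamino)methane in MeCN then aminomethylates its one free ring carbon to (2R)-1-{7-[(dimethylamino)methyl]-4,6-dihydroxy-2-(prop-1-en-2-yl)-2,3-dihydro-1-benzofuran-5-yl}-2-methylpropan-1-one F2. Heating F2 with 8 and DBU in dioxane at 90 °C lactonises 8 to 10, while F2 loses dimethylamine to the quinone methide (2R)-4-hydroxy-7-methylidene-5-(2-methylpropanoyl)-2-(prop-1-en-2-yl)-2,3-dihydro-1-benzofuran-6(7H)-one F3. Pyrone 10 traps F3 at C3 and the fallback comes back to the route at 13, with no palladium present during the hot stage.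

Second, step 2. Mono-iodination of a substrate with two equivalent reactive carbons may give di-iodide plus recovered 3, and 4 is light-sensitive.

The fallback sets out from 3 and inverts the order of the two electrophilic substitutions. Bis(dimethylamino)methane (1.0 equiv, MeCN, 0 °C) gives the mono-Mannich base 1-{3-[(dimethylamino)methyl]-2,4,6-trihydroxyphenyl}-2-methylpropan-1-one F4, which separates as its zwitterion and so escapes a second aminomethylation. I2/NaHCO3 in THF/H2O then iodinates its single remaining ring carbon, and the fallback comes back to the route at 5.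

Third, step 3. Mannich base 5 may lose dimethylamine prematurely and self-condense through O-alkylation, or may deiodinate.

The fallback sets out from 4 (together with 8) and reverses the polarity of the methylene transfer. DBU in toluene at 90 °C converts 8 into isolated 10, which with bis(dimethylamino)methane gives the pyrone Mannich base 3-[(dimethylamino)methyl]-6-ethyl-4-hydroxy-5-methyl-2H-pyran-2-one F5. Warmed with 4 in dioxane, F5 loses dimethylamine to 6-ethyl-5-methyl-3-methylidene-2H-pyran-2,4(3H)-dione F6, which the only free ring carbon of 4 attacks in a Friedel–Crafts-type Michael addition. The fallback comes back to the route at 12, which is isolated and carried through the palladium stage of step 5 to 13.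

**Further compounds**
F1 | step 5 | (2R)-1-[4,6-dihydroxy-2-(prop-1-en-2-yl)-2,3-dihydro-1-benzofuran-5-yl]-2-methylpropan-1-one | C=C(C)[C@H]1Cc2c(O)c(C(=O)C(C)C)c(O)cc2O1
F2 | step 5 | (2R)-1-{7-[(dimethylamino)methyl]-4,6-dihydroxy-2-(prop-1-en-2-yl)-2,3-dihydro-1-benzofuran-5-yl}-2-methylpropan-1-one | C=C(C)[C@H]1Cc2c(O)c(C(=O)C(C)C)c(O)c(CN(C)C)c2O1
F3 | step 5 | (2R)-4-hydroxy-7-methylidene-5-(2-methylpropanoyl)-2-(prop-1-en-2-yl)-2,3-dihydro-1-benzofuran-6(7H)-one | C=C(C)[C@H]1CC2=C(O1)C(=C)C(=O)C(C(=O)C(C)C)=C2O
F4 | step 2 | 1-{3-[(dimethylamino)methyl]-2,4,6-trihydroxyphenyl}-2-methylpropan-1-one | CC(C)C(=O)c1c(O)cc(O)c(CN(C)C)c1O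
F5 | step 3 | 3-[(dimethylamino)methyl]-6-ethyl-4-hydroxy-5-methyl-2H-pyran-2-one | CCc1oc(=O)c(CN(C)C)c(O)c1C
F6 | step 3 | 6-ethyl-5-methyl-3-methylidene-2H-pyran-2,4(3H)-dione | CCC1=C(C)C(=O)C(=C)C(=O)O1
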